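**Plan**

Numbering (iridoid): C1 acetal carbon, O2, C3=C4 (C11 on C4), C5, C6, C7, C8 (C10 on C8), C9. β is the face of H-5 and H-9.
Enabling feature: on the cyclopentane C5–C6–C7–C8–C9, the oxygen on C7 and carbon C10 on C8 are cis (both β) and the C8 hydroxyl is α. C7–O···C10 is therefore a latent cis-fused oxetane, and C7 and C8 are both carbonyl-type carbons.
Cuts, in order: the esters at O1 and O7. Then C10–OH is tied back to O7 (oxetane) and H-9/O-1 are removed (C1=C9). Then C7–C8 and O7–C10 are cut together (retro Paternò–Büchi), giving a flat 4H-pyran with CH2CHO on C5 and a silyl enol ether C8=C10 on C9. Then C9–C8 and C4–C11 (enol ether acylations), and last C5–C9/C1–O2 (hetero-Diels–Alder).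
Forward order: the pyran ring first, then the cyclopentane, together with the temporary oxetane, in the photochemical step. This is the last ring closure of the skeleton. Ring strain then drives hydrolysis of the oxetane at C10. The aryl ring comes with p-coumaric acid.
Stereochemistry: C5 comes from the chiral chromium catalyst. C7 and C8 come from C5 in the photocycloaddition, and their mutual relation is fixed by the cis fusion of the four-membered ring. C9 is set by protonation anti to the C8 silyloxy group. C1 is set by axial addition and, at the end, by acylation of the β-lactol.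

Key step: step 8

Assumption: the (1S,2R)-aminoindanol-derived chromium complex is taken to give the (4R) adduct 7. If the sense of induction is the opposite, the equally available (1R,2S) complex is used.

**Route**

Step 1
Reactants: 1 but-3-enoic acid; 2 N,O-dimethylhydroxylamine hydrochloride
Product: 3 N-methoxy-N-methylbut-3-enamide
Conditions: EDC·HCl, N-methylmorpholine, CH2Cl2, 0 °C to rt
Reagents that add atoms: none
Why: Carbodiimide amide coupling under weakly basic conditions should give the Weinreb amide without moving the β,γ-double bond into conjugation; no stereocentre is formed.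

Step 2
Reactants: 3 N-methoxy-N-methylbut-3-enamide; 4 (E)-crotonaldehyde
Product: 5 (E)-N-methoxy-N-methyl-5-oxopent-3-enamide
Conditions: second-generation Hoveyda–Grubbs catalyst RuCl2(H2IMes)(=CH-C6H4-2-OiPr) (2.5 mol %), 4 (5 equiv), CH2Cl2, 40 °C
Reagents that add atoms: none
Why: Olefin cross-metathesis of a terminal alkene with an excess of an enal partner is a standard entry to (E)-enals, the E geometry being the thermodynamic outcome.

Step 3
Reactants: 5 (E)-N-methoxy-N-methyl-5-oxopent-3-enamide; 6 ethyl vinyl ether
Product: 7 2-[(2S,4R)-2-ethoxy-3,4-dihydro-2H-pyran-4-yl]-N-methoxy-N-methylacetamide (2,4-cis)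
Conditions: CrCl(L) (5 mol %; L = dianion of (1S,2R)-1-{[3-(1-adamantyl)-2-hydroxy-5-methylbenzylidene]amino}indan-2-ol), 4 Å MS, 6 (10 equiv, neat), rt
Reagents that add atoms: none
Why: Catalytic enantioselective inverse-electron-demand hetero-Diels–Alder reaction of a β-substituted enal with a vinyl ether: the chiral trivalent chromium Lewis acid binds the formyl oxygen and shields one face of the oxadiene, which sets C5 (R), and the endo approach gives the 2,4-cis acetal, whose centre C1 is erased in step 5.

Step 4
Reactants: 7 2-[(2S,4R)-2-ethoxy-3,4-dihydro-2H-pyran-4-yl]-N-methoxy-N-methylacetamide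
Product: 9 methyl (2S,4R)-2-ethoxy-4-{2-[methoxy(methyl)amino]-2-oxoethyl}-3,4-dihydro-2H-pyran-5-carboxylate, via trichloromethyl ketone 8 (not isolated)
Conditions: Cl3CCOCl, pyridine, CH2Cl2, 0 °C to rt; then MeOH, K2CO3 (cat.), rt
Reagents that add atoms: trichloroacetyl chloride ClC(=O)C(Cl)(Cl)Cl; methanol CO
Why: Electrophilic C-acylation of the enol ether β-carbon C4 followed by haloform-type cleavage of the trichloromethyl ketone with methanol installs C11 as the ester, makes the two halves of the pyran different before C1 loses its stereocentre, and leaves C5 untouched.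

Step 5
Reactants: 9 methyl (2S,4R)-2-ethoxy-4-{2-[methoxy(methyl)amino]-2-oxoethyl}-3,4-dihydro-2H-pyran-5-carboxylate
Product: 11 methyl (4S)-5-acetyl-4-{2-[methoxy(methyl)amino]-2-oxoethyl}-4H-pyran-3-carboxylate, via 4H-pyran 10 (not isolated)
Conditions: Ac2O (6 equiv), BF3·OEt2 (0.5 equiv), CH2Cl2, −30 °C to rt; aq. NaHCO3
Reagents that add atoms: acetic anhydride CC(=O)OC(C)=O
Why: Lewis acid acylation of an acetal through its enol ether: ionisation and loss of H-9 give 10, whose only electron-rich double bond C1=C9 is C-acetylated at C9 and re-forms by proton loss, while C3=C4 is switched off by the ester and C5, now the sole stereocentre, is not touched.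

Step 6
Reactants: 11 methyl (4S)-5-acetyl-4-{2-[methoxy(methyl)amino]-2-oxoethyl}-4H-pyran-3-carboxylate
Product: 12 methyl (4S)-4-{2-[methoxy(methyl)amino]-2-oxoethyl}-5-[1-(triethylsilyloxy)ethenyl]-4H-pyran-3-carboxylate
Conditions: Et3SiOTf, Et3N, CH2Cl2, −78 to 0 °C
Reagents that add atoms: triethylsilyl triflate CC[Si](CC)(CC)OS(=O)(=O)C(F)(F)F
Why: Soft enolisation of a vinylogous ester ketone, the usual way to 1-alkoxy-3-silyloxy-1,3-dienes, can only take place at C10 because C9 carries no hydrogen, so the position of the silyl enol ether is unambiguous.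

Step 7
Reactants: 12 methyl (4S)-4-{2-[methoxy(methyl)amino]-2-oxoethyl}-5-[1-(triethylsilyloxy)ethenyl]-4H-pyran-3-carboxylate
Product: 13 methyl (4S)-4-(2-oxoethyl)-5-[1-(triethylsilyloxy)ethenyl]-4H-pyran-3-carboxylate
Conditions: iBu2AlH (1.1 equiv), THF, −78 °C; aq. potassium sodium tartrate, 0 °C
Reagents that add atoms: none
Why: Weinreb amide reduction stops at the chelated tetrahedral aluminate and releases the aldehyde on neutral work-up, and at −78 °C with one equivalent the vinylogous carbonate at C4 and the silyl dienol ether should survive.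

Step 8
Reactants: 13 methyl (4S)-4-(2-oxoethyl)-5-[1-(triethylsilyloxy)ethenyl]-4H-pyran-3-carboxylate
Product: 14 tricyclic oxetane (cyclopenta[c]pyran with C1=C9 and C3=C4; oxetane oxygen bridging C7 and C10 on the β face; OSiEt3 on C8 α; H-5 β; methyl ester on C4)
Conditions: hν (300 nm lamps, Pyrex), 3 mM in degassed C6H6, 10 °C
Reagents that add atoms: none
Why: n→π* excitation of the aliphatic formyl group (the ester-conjugated enol ether and the silyloxydiene should be transparent above 290 nm) gives the singlet aldehyde, whose electrophilic oxygen attacks the terminal carbon C10 of the tethered electron-rich C8=C10 bond while C7 bonds to C8, an intramolecular Paternò–Büchi [2+2] that joins two carbonyl-derived carbons which ground-state chemistry would not unite (a Lewis acid would make the Mukaiyama aldol bond C7–C10 and a six-membered ring). The closest known reactions are the Paternò–Büchi additions of aldehydes to silyl enol ethers (3-silyloxyoxetanes), those of aliphatic aldehydes to 1,3-dienes and furans from the singlet state, and intramolecular versions that give ring-fused oxetanes. The cyclopentane closes in the straight 5-exo mode (three-atom tether C6–C5–C9, C7 to the inner alkene carbon C8) and the oxetane in the same event through O7–C10, giving a cis-fused 6-oxabicyclo[3.2.0]heptane. Because a four-membered ring can only be cis-fused, O7 and C10 end on one face and the silyloxy group on the other, which is the 7β,8α,10β pattern of the target, and the face is controlled by C5: the side chain leaves C5 on the α face, C8=C10 must twist out of the pyran plane to meet C7, the C8 substituent on the C5 side is thereby pushed to the face of H-5, and in the preferred s-trans diene rotamer (OSiEt3 next to H-1, away from C5 and C6) that substituent is C10. Regioselectivity (O to C10) is secured twice, by the polarity of the enol ether and by the tether, and chemoselectivity by the ester, which deactivates C3=C4, and by strain, since addition across C1=C9 or C3=C4 would need a cyclobutane or a bicyclo[2.1.1]hexane. The flat 4H-pyran has no γ-hydrogen (C4 and C9 are sp2), so γ-hydrogen abstraction is excluded, and the diene quenches any triplet aldehyde before α-cleavage.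

Step 9
Reactants: 14 tricyclic oxetane
Product: 15 1β-(2,2,2-trichloroethyl) acetal of the oxetane (H-9 β; cis ring fusion; C3=C4 kept)
Conditions: Cl3CCH2OH (5 equiv), PPTS (10 mol %), CH2Cl2, 0 °C to rt
Reagents that add atoms: 2,2,2-trichloroethanol OCC(Cl)(Cl)Cl
Why: Acid-catalysed addition of an alcohol to an enol ether (as in tetrahydropyranyl ether formation) acts only on the electron-rich C1=C9, the proton reaching C9 from the β face opposite the C8 silyloxy group to give the favoured cis fusion and the alcohol adding axially at C1 from the β face (anomeric effect), reversibly and therefore under thermodynamic control.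

Step 10
Reactants: 15 1β-(2,2,2-trichloroethyl) acetal of the oxetane
Product: 16 1β-O-trichloroethyl 7β,8α,10-triol methyl ester
Conditions: 0.2 M H2SO4, THF/H2O 3:1, rt to 40 °C
Reagents that add atoms: water O
Why: Strain-driven acid hydrolysis of the oxetane by SN2 attack of water at the primary carbon C10 leaves the C7–O bond and hence the 7β configuration intact, the tertiary triethylsilyl ether is hydrolysed in the same medium, and the electron-poor trichloroethyl acetal and the vinylogous carbonate should resist dilute acid.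

Step 11
Reactants: 16 1β-O-trichloroethyl 7β,8α,10-triol methyl ester
Product: 17 1β-O-trichloroethyl 7β,8α,10,11-tetraol
Conditions: iBu2AlH (7 equiv), THF/CH2Cl2, −78 to −20 °C; aq. potassium sodium tartrate
Reagents that add atoms: none
Why: Hydride reduction of the β-alkoxyacrylate to the allylic alcohol is the standard way to the C11 carbinol of iridoids, and it is placed before any other ester is present.

Step 12
Reactants: 17 1β-O-trichloroethyl 7β,8α,10,11-tetraol
Product: 18 10,11-bis-O-(tert-butyldimethylsilyl) ether with free 7β-OH and 8α-OH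
Conditions: TBSCl (2.2 equiv), imidazole, DMF, 0 °C
Reagents that add atoms: tert-butyldimethylsilyl chloride CC(C)(C)[Si](C)(C)Cl
Why: Chemoselective silylation of the two primary alcohols relies on the much lower reactivity of the hindered secondary C7 and the tertiary C8 hydroxyl groups.

Step 13
Reactants: 19 (E)-p-coumaric acid
Product: 21 (E)-4-(tert-butyldimethylsilyloxy)cinnamic acid, via bis-silyl derivative 20 (not isolated)
Conditions: TBSCl (2.2 equiv), imidazole, DMF, rt; then THF/H2O/AcOH 3:1:1, rt
Reagents that add atoms: tert-butyldimethylsilyl chloride CC(C)(C)[Si](C)(C)Cl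
Why: Exhaustive silylation followed by selective hydrolysis of the labile silyl ester is the routine protection of a phenolic acid.

Step 14
Reactants: 18 10,11-bis-O-TBS ether; 21 (E)-4-(tert-butyldimethylsilyloxy)cinnamic acid
Product: 22 7-O-[(E)-4-(tert-butyldimethylsilyloxy)cinnamoyl] ester of 18
Conditions: DCC, DMAP, CH2Cl2, rt
Reagents that add atoms: none
Why: Steglich esterification acylates the only reactive hydroxyl group (7β-OH) with retention, the tertiary 8α-OH being inert.

Step 15
Reactants: 22 7-O-cinnamoyl trichloroethyl acetal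
Product: 23 1β-lactol
Conditions: Zn dust, AcOH/THF 1:5, 0 °C to rt
Reagents that add atoms: none
Why: Reductive β-elimination of the 2,2,2-trichloroethyl group with zinc frees the lactol under conditions orthogonal to silyl ethers, esters and the acid-sensitive enol ether.

Step 16
Reactants: 23 1β-lactol; 24 isovaleryl chloride
Product: 25 tris-O-TBS luzonoid A
Conditions: pyridine, DMAP (cat.), CH2Cl2, −20 to 0 °C
Reagents that add atoms: none
Why: O-acylation of the lactol, which as in iridoid aglycones should sit as the pseudo-axial β-anomer trans to the C9–C8 bond, fixes the 1β-acyloxy acetal with retention, and the tertiary alcohol does not compete.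

Step 17
Reactants: 25 tris-O-TBS luzonoid A
Product: 26 luzonoid A
Conditions: HF·pyridine, pyridine, THF, 0 °C to rt
Reagents that add atoms: none
Why: Buffered fluoride desilylation removes the two primary and the aryl silyl ethers without base, so acyl migration from O7 to O10 and cleavage of the acyl acetal should be avoided.

**Compound list**

1 | but-3-enoic acid | C=CCC(=O)O | starting material
2 | N,O-dimethylhydroxylamine hydrochloride | CNOC.Cl | starting material
3 | N-methoxy-N-methylbut-3-enamide | C=CCC(=O)N(C)OC | intermediate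
4 | (E)-crotonaldehyde | C/C=C/C=O | starting material
5 | (E)-N-methoxy-N-methyl-5-oxopent-3-enamide | O=C/C=C/CC(=O)N(C)OC | intermediate
6 | ethyl vinyl ether | C=COCC | starting material
7 | 2-[(2S,4R)-2-ethoxy-3,4-dihydro-2H-pyran-4-yl]-N-methoxy-N-methylacetamide | CCO[C@H]1OC=C[C@@H](CC(=O)N(C)OC)C1 | intermediate
8 | 5-trichloroacetyl derivative of 7 (not isolated) | CCO[C@H]1OC=C(C(=O)C(Cl)(Cl)Cl)[C@@H](CC(=O)N(C)OC)C1 | intermediate
9 | methyl (2S,4R)-2-ethoxy-4-{2-[methoxy(methyl)amino]-2-oxoethyl}-3,4-dihydro-2H-pyran-5-carboxylate | CCO[C@H]1OC=C(C(=O)OC)[C@@H](CC(=O)N(C)OC)C1 | intermediate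
10 | methyl (4S)-4-{2-[methoxy(methyl)amino]-2-oxoethyl}-4H-pyran-3-carboxylate (not isolated) | O1C=C(C(=O)OC)[C@@H](CC(=O)N(C)OC)C=C1 | intermediate
11 | methyl (4S)-5-acetyl-4-{2-[methoxy(methyl)amino]-2-oxoethyl}-4H-pyran-3-carboxylate | O1C=C(C(=O)OC)[C@@H](CC(=O)N(C)OC)C(C(C)=O)=C1 | intermediate
12 | methyl (4S)-4-{2-[methoxy(methyl)amino]-2-oxoethyl}-5-[1-(triethylsilyloxy)ethenyl]-4H-pyran-3-carboxylate | O1C=C(C(=O)OC)[C@@H](CC(=O)N(C)OC)C(C(=C)O[Si](CC)(CC)CC)=C1 | intermediate
13 | methyl (4S)-4-(2-oxoethyl)-5-[1-(triethylsilyloxy)ethenyl]-4H-pyran-3-carboxylate | O1C=C(C(=O)OC)[C@@H](CC=O)C(C(=C)O[Si](CC)(CC)CC)=C1 | intermediate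
14 | tricyclic oxetane (7β,10-epoxy, 8α-OSiEt3, C1=C9, C3=C4, H-5 β, C11 methyl ester) | O1C=C(C(=O)OC)[C@H]2C[C@@H]3OC[C@]3(O[Si](CC)(CC)CC)C2=C1 | intermediate
15 | 1β-(2,2,2-trichloroethyl) acetal of the oxetane (H-9 β) | ClC(Cl)(Cl)CO[C@@H]1OC=C(C(=O)OC)[C@H]2C[C@@H]3OC[C@]3(O[Si](CC)(CC)CC)[C@@H]12 | intermediate
16 | 1β-O-trichloroethyl 7β,8α,10-triol methyl ester | ClC(Cl)(Cl)CO[C@@H]1OC=C(C(=O)OC)[C@H]2C[C@H](O)[C@](O)(CO)[C@@H]12 | intermediate
17 | 1β-O-trichloroethyl 7β,8α,10,11-tetraol | ClC(Cl)(Cl)CO[C@@H]1OC=C(CO)[C@H]2C[C@H](O)[C@](O)(CO)[C@@H]12 | intermediate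
18 | 10,11-bis-O-TBS ether of 17 | ClC(Cl)(Cl)CO[C@@H]1OC=C(CO[Si](C)(C)C(C)(C)C)[C@H]2C[C@H](O)[C@](O)(CO[Si](C)(C)C(C)(C)C)[C@@H]12 | intermediate
19 | (E)-p-coumaric acid | OC(=O)/C=C/c1ccc(O)cc1 | starting material
20 | tert-butyldimethylsilyl (E)-4-(tert-butyldimethylsilyloxy)cinnamate (not isolated) | CC(C)(C)[Si](C)(C)OC(=O)/C=C/c1ccc(O[Si](C)(C)C(C)(C)C)cc1 | intermediate
21 | (E)-4-(tert-butyldimethylsilyloxy)cinnamic acid | OC(=O)/C=C/c1ccc(O[Si](C)(C)C(C)(C)C)cc1 | intermediate
22 | 7-O-[(E)-4-(TBSO)cinnamoyl] ester of 18 | ClC(Cl)(Cl)CO[C@@H]1OC=C(CO[Si](C)(C)C(C)(C)C)[C@H]2C[C@H](OC(=O)/C=C/c3ccc(O[Si](C)(C)C(C)(C)C)cc3)[C@](O)(CO[Si](C)(C)C(C)(C)C)[C@@H]12 | intermediate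
23 | 1β-lactol | O[C@@H]1OC=C(CO[Si](C)(C)C(C)(C)C)[C@H]2C[C@H](OC(=O)/C=C/c3ccc(O[Si](C)(C)C(C)(C)C)cc3)[C@](O)(CO[Si](C)(C)C(C)(C)C)[C@@H]12 | intermediate
24 | isovaleryl chloride | CC(C)CC(=O)Cl | starting material
25 | tris-O-TBS luzonoid A | CC(C)CC(=O)O[C@@H]1OC=C(CO[Si](C)(C)C(C)(C)C)[C@H]2C[C@H](OC(=O)/C=C/c3ccc(O[Si](C)(C)C(C)(C)C)cc3)[C@](O)(CO[Si](C)(C)C(C)(C)C)[C@@H]12 | intermediate
26 | luzonoid A | CC(C)CC(=O)O[C@@H]1OC=C(CO)[C@H]2C[C@H](OC(=O)/C=C/c3ccc(O)cc3)[C@](O)(CO)[C@@H]12 | target

Total step count: 17. Longest linear sequence: 16 (steps 1–12 and 14–17).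

**Steps most likely to fail**

1. Step 8. Radiationless decay of the aldehyde–diene exciplex, energy transfer to the diene, or poor facial selectivity may make the photocycloaddition inefficient.

2. Step 10. SN2 attack of water at the neopentyl-type C10 may be slow, or a semipinacol shift of a ring carbon to C10 with ring enlargement may compete. In the fallback, from 15, MgBr2·OEt2 in Et2O/CH2Cl2 opens the oxetane with the better nucleophile bromide to the 10-bromo-7-alcohol F1. Bu4NF removes the silyl group, and the C8 alkoxide closes the 8,10-epoxide F2. Dilute HClO4 in aqueous THF opens this epoxide at C10, with C8 unchanged, and comes back to the route at 16.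

3. Step 5. The 4H-pyran may decompose or lose hydride under the Lewis acid (erosion of C5), or C-acetylation may be incomplete. In the fallback, from 9, TMSOTf/iPr2NEt gives 10, now isolated. N-iodosuccinimide with AgNO3 (cat.) in MeCN iodinates C9 to the vinyl iodide F3. Stille coupling with Bu3Sn–C(OEt)=CH2 (Pd(PPh3)4, CuI, DMF) gives the 2-ethoxydiene F4. Wet oxalic acid on silica hydrolyses the enol ether and comes back to the route at 11.

**Further compounds**

F1 | step 10 | 10-bromo-7-alcohol | ClC(Cl)(Cl)CO[C@@H]1OC=C(C(=O)OC)[C@H]2C[C@H](O)[C@](O[Si](CC)(CC)CC)(CBr)[C@@H]12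
F2 | step 10 | 8,10-epoxide | ClC(Cl)(Cl)CO[C@@H]1OC=C(C(=O)OC)[C@H]2C[C@H](O)[C@]3(CO3)[C@@H]12
F3 | step 5 | vinyl iodide | O1C=C(C(=O)OC)[C@@H](CC(=O)N(C)OC)C(I)=C1
F4 | step 5 | 2-ethoxydiene | O1C=C(C(=O)OC)[C@@H](CC(=O)N(C)OC)C(C(=C)OCC)=C1
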